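## Overview

- **Atom labels.** Heavy atoms of the target in SMILES order, ester and N‑methyl carbons left out: C1–C2 ethyl, C3=C4, C5, spiro C6, C7, O8, C9, C10, C11, C12=C13, C14, C15, C16, C17 (CO2Me), C18, C19, C20, N21, C22. Ring A is C12–C16; ring B is C13, C14, C17, C18, C19.
- **Cuts, in retrosynthetic order.** N21–C20 and N21–C22 (double reductive amination); O8–C3 and C4=C5 (hemiketal dehydration, Horner–Wadsworth–Emmons); C6–C19 between the two quaternary carbons ([3,3]); C10=C11 (metathesis); the C5 acyl–O bond; C12–C11 (allylation); C13=C19 (aldol); C17–C18 (alkylation); C14–C17 (Michael).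
- **Enabling feature.** The C6–C19 bond is allylic to the tetrasubstituted C12=C13 alkene inside the cycloheptene (C6, C9, C10, C11, C12, C13, C19), and C6 bears the one‑carbon arm C5. The carbocycle is therefore the Ireland–Claisen image of a seven‑membered lactone (O, C5, C6, C9, C10, C11, C12) spiro at C12 to a ring A/ring B bicyclo[3.3.0]octene with a C13=C19 alkene.
- **Forward ring order.** Ring A is bought as cyclopentenone; ring B closes by aldol condensation, the spiro lactone by ring‑closing metathesis, the cycloheptene by the Claisen step, the dihydropyran by hemiketal dehydration, and the piperidine last by double reductive amination.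
- **Stereochemistry.** C14 comes from an asymmetric Michael addition and C9 from a rhodium‑catalysed asymmetric vinyl addition. The temporary C12 carbinol comes from a catalyst‑controlled allylation and is relayed to C19 and C6 in the key step. C17 is set by kinetic protonation after dealkoxycarbonylation.

Key step: step 14

Assumption: the nearly flat bicyclic enone has no useful facial bias, so the hand of the bisphosphine in the allylation is whichever delivers allyl syn to H14 (to be fixed by NOE in a first run); racemic chloropropanediol is used because its stereocentre is oxidised away.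

Abbreviations: TBDPS = tert‑butyldiphenylsilyl, Bn = benzyl.

## Route

**Step 1**
Reactants: 1 cyclopent‑2‑en‑1‑one; 2 dimethyl malonate
Product: 3 dimethyl (S)‑2‑(3‑oxocyclopentyl)malonate
Conditions: LiAl[(S)‑BINOLate]2 (10 mol %, from LiAlH4 and (S)‑BINOL), KOtBu (9 mol %), 4 Å MS, THF, rt
Reagents that add atoms: none
Why: Catalytic asymmetric Michael addition in which the aluminium centre activates the enone and the lithium binaphthoxide delivers the malonate to one enantioface, the ligand hand being the one that gives S at C14 (the S ligand by analogy with cyclohexenone).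

**Step 2**
Reactants: 4 3‑chloropropane‑1,2‑diol (racemic)
Product: 5 1‑chloro‑3‑(tert‑butyldiphenylsilyloxy)propan‑2‑ol
Conditions: TBDPSCl, imidazole, CH2Cl2, 0 °C
Reagents that add atoms: tert‑butyl(chloro)diphenylsilane, CC(C)(C)[Si](Cl)(c1ccccc1)c1ccccc1
Why: Silyl ether formation with a bulky chlorosilane is selective for the primary hydroxyl, and TBDPS is chosen because it must later survive hot LiCl in wet DMSO.

**Step 3**
Reactants: 5 1‑chloro‑3‑(tert‑butyldiphenylsilyloxy)propan‑2‑ol
Product: 6 1‑chloro‑3‑(tert‑butyldiphenylsilyloxy)propan‑2‑one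
Conditions: Dess–Martin periodinane, NaHCO3, CH2Cl2, rt
Reagents that add atoms: none
Why: Dess–Martin oxidation converts the secondary alcohol to the ketone under near‑neutral conditions that leave the C–Cl bond and the silyl ether alone.

**Step 4**
Reactants: 3 dimethyl (S)‑2‑(3‑oxocyclopentyl)malonate; 6 1‑chloro‑3‑(tert‑butyldiphenylsilyloxy)propan‑2‑one
Product: 7 dimethyl 2‑[(S)‑3‑oxocyclopentyl]‑2‑[2‑oxo‑3‑(tert‑butyldiphenylsilyloxy)propyl]malonate
Conditions: NaH (1.0 equiv), THF–DMF, 0 °C; then 6, NaI (10 mol %), 0 °C → rt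
Reagents that add atoms: none
Why: SN2 C‑alkylation of the sodium malonate by an α‑halo ketone (iodide made in situ, Finkelstein) forms C17–C18; one equivalent of base deprotonates only the malonate C–H, so the ketone enolate that could trigger a retro‑Michael loss of C14 is not formed, and C17 carries two identical esters and is no stereocentre.

**Step 5**
Reactants: 7 alkylated malonate diketone
Product: 9 dimethyl (6aS)‑3‑[(tert‑butyldiphenylsilyloxy)methyl]‑4‑oxo‑4,5,6,6a‑tetrahydropentalene‑1,1(2H)‑dicarboxylate (ketone C12; alkene C13=C19), via aldol adduct 8 (not isolated)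
Conditions: pyrrolidine (30 mol %), AcOH (30 mol %), toluene, 50 °C
Reagents that add atoms: none
Why: Amine–acid‑catalysed intramolecular aldol condensation of a 1,6‑diketone, in which the cyclopentanone enamine attacks the C19 ketone through C13 (five‑membered ring B) and dehydration to the conjugated enone is the only irreversible outlet (the C18‑to‑C12 aldol gives a bridged carbinol that cannot dehydrate); C14 is not acidic in the product.

**Step 6**
Reactants: 9 bicyclic enone
Product: 10 dimethyl (4S,6aS)‑4‑allyl‑3‑[(tert‑butyldiphenylsilyloxy)methyl]‑4‑hydroxy‑4,5,6,6a‑tetrahydropentalene‑1,1(2H)‑dicarboxylate (C12 carbinol, OH anti to H14)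
Conditions: AgF (5 mol %), DIFLUORPHOS (5 mol %, the enantiomer giving the 12S carbinol), allylSi(OMe)3, MeOH (1 equiv), THF, −78 → −40 °C
Reagents that add atoms: allyltrimethoxysilane, C=CC[Si](OC)(OC)OC
Why: Silver‑catalysed asymmetric Sakurai–Hosomi‑type allylation adds 1,2 to conjugated ketones, and because the enone offers little bias of its own the chiral bisphosphine decides the face, allyl entering syn to H14 so that the C12 oxygen lies anti to H14.

**Step 7**
Reactants: 10 allyl carbinol
Product: 11 dimethyl (4S,6aS)‑3‑[(tert‑butyldiphenylsilyloxy)methyl]‑4‑hydroxy‑4‑[(E)‑prop‑1‑enyl]‑4,5,6,6a‑tetrahydropentalene‑1,1(2H)‑dicarboxylate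
Conditions: RuHCl(CO)(PPh3)3 (5 mol %), toluene, 80 °C
Reagents that add atoms: none
Why: Ruthenium hydride alkene isomerisation (hydrometalation then β‑hydride elimination) moves the terminal alkene by one position to the E‑propenyl group and stops there because C12 bears no hydrogen.

**Step 8**
Reactants: 12 furan‑2(5H)‑one
Product: 13 (R)‑4‑vinyldihydrofuran‑2(3H)‑one
Conditions: [Rh(cod)2]PF6 (3 mol %), (R)‑BINAP, CH2=CHBF3K, toluene–H2O, 100 °C
Reagents that add atoms: potassium vinyltrifluoroborate, [K+].C=C[B-](F)(F)F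
Why: Rhodium‑catalysed asymmetric 1,4‑addition of a vinylboron reagent (Hayashi–Miyaura type) sets C9 and brings C10, the BINAP hand being the one that gives R by analogy with cyclic enones.

**Step 9**
Reactants: 13 (R)‑4‑vinyldihydrofuran‑2(3H)‑one
Product: 14 (3R,4S)‑3‑[(benzyloxy)methyl]‑4‑vinyldihydrofuran‑2(3H)‑one
Conditions: LiN(iPr)2, THF, −78 °C; BnOCH2Cl, −78 → −40 °C
Reagents that add atoms: benzyl chloromethyl ether, ClCOCc1ccccc1
Why: Alkylation of the lactone lithium enolate brings C7 and O8 and occurs anti to the neighbouring vinyl group, although the C6 centre it creates is erased again in the key step.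

**Step 10**
Reactants: 14 (3R,4S)‑3‑[(benzyloxy)methyl]‑4‑vinyldihydrofuran‑2(3H)‑one
Product: 17 (2R,3S)‑2‑[(benzyloxy)methyl]‑3‑[(tert‑butyldiphenylsilyloxy)methyl]pent‑4‑enoic acid, via potassium hydroxy carboxylate 15 (not isolated), via bis‑silyl compound 16 (not isolated)
Conditions: KOH, MeOH–H2O, rt, evaporate; TBDPSCl, imidazole, DMF, rt; K2CO3, MeOH–THF–H2O, rt; pH 4 work‑up
Reagents that add atoms: potassium hydroxide, [K+].[OH-]; tert‑butyl(chloro)diphenylsilane, CC(C)(C)[Si](Cl)(c1ccccc1)c1ccccc1
Why: Saponification, exhaustive silylation and selective methanolysis of the labile silyl ester is the standard way to a silyl‑protected hydroxy acid that cannot relactonise; epimerisation at C6 would be without consequence.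

**Step 11**
Reactants: 11 propenyl carbinol; 17 (2R,3S)‑acid
Product: 19 tertiary allylic ester diene (C12–O–C5 ester of 11 with 17), via acid chloride 18 (not isolated)
Conditions: 17, Me2C=C(Cl)NMe2, CH2Cl2, 0 °C → rt; 11, LiN(SiMe3)2, THF, −78 °C, then the acid chloride, −78 → 0 °C
Reagents that add atoms: none
Why: O‑acylation of a hindered tertiary lithium alkoxide by an acid chloride made under neutral conditions with an α‑chloro enamine, cold and acid‑free so that the doubly allylic C12–O bond cannot ionise.

**Step 12**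
Reactants: 19 tertiary allylic ester diene
Product: 20 unsaturated spiro lactone (oxepinone O, C5, C6, C9, C10=C11, C12)
Conditions: second‑generation Grubbs catalyst (5–10 mol %), CH2Cl2 (2 mM), 40 °C
Reagents that add atoms: none
Why: Ring‑closing metathesis starts at the monosubstituted vinyl group on C9 and closes onto the propenyl group with loss of propene, the tetrasubstituted C13=C19 alkene being inert to the catalyst.

**Step 13**
Reactants: 20 unsaturated spiro lactone
Product: 21 saturated spiro lactone (oxepan‑2‑one O, C5, C6, C9, C10, C11, C12; ring oxygen on C12 anti to H14)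
Conditions: 2‑nitrobenzenesulfonyl hydrazide (excess, in portions), Et3N, CH2Cl2, rt
Reagents that add atoms: none
Why: Diimide reduction transfers hydrogen concertedly to the disubstituted C10=C11 alkene only, sparing the tetrasubstituted alkene, the benzyl ether and the allylic C–O bond, and it removes the in‑ring allyl unit that would otherwise divert the next step toward a vinylcyclopropane.

**Step 14**
Reactants: 21 saturated spiro lactone
Product: 24 cycloheptene carboxylic acid with C6 and C19 quaternary, via silyl ketene acetal 22 (not isolated), via trimethylsilyl ester 23 (not isolated)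
Conditions: Me3SiCl–Et3N (premixed), THF, −78 °C; KN(SiMe3)2 added dropwise, −78 → 0 °C; toluene, 110 °C; 1 M HCl–THF, rt
Reagents that add atoms: none
Why: KN(SiMe3)2 deprotonates C6, the only enolisable carbon because C17 is a malonate carbon without hydrogen, and the enolate is silylated at once by the Me3SiCl already present, so loss of the β‑benzyloxy group is outrun and ketene acetal 22 forms with its C6=C5 geometry fixed by the ring. On heating, the array C6=C5–O–C12–C13=C19 undergoes a concerted suprafacial [3,3] sigmatropic shift (Ireland–Claisen rearrangement) that forms C6–C19, breaks C12–O and moves the alkene to C12=C13. The closest known reaction type is the Ireland–Claisen rearrangement of silyl ketene acetals of alkenyl lactones to cycloalkenecarboxylic acids, together with Ireland–Claisen syntheses of vicinal quaternary carbons. The cycloheptene (C6, C9, C10, C11, C12, C13, C19) closes by this sigmatropic transposition of the lactone ring through a boat transition state, a chair being out of reach when a three‑carbon tether spans the first and fourth atoms of the array. C19 is controlled by the C12 carbinol centre (the new bond forms on the alkene face from which oxygen departs, anti to H14), and C6 by the ring‑locked ketene acetal and the boat, which point the C5 carboxyl toward the carbocycle being formed and the C7 arm away from it. The step needs the [3,3] path to win over ionisation of the tertiary allylic C–O bond and over any other allyl partner; a non‑polar medium free of Lewis acid, the intramolecular hold on both fully substituted termini, the ester‑to‑carboxylate driving force and the absence of a second allyl unit after step 13 secure this.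

**Step 15**
Reactants: 24 cycloheptene carboxylic acid
Product: 25 primary alcohol (C5 as CH2OH)
Conditions: BH3·SMe2, THF, 0 °C → rt; MeOH quench
Reagents that add atoms: none
Why: Borane reduction of a carboxylic acid through its acyloxyborane is much faster than attack on methyl esters or hydroboration of a tetrasubstituted alkene.

**Step 16**
Reactants: 25 primary alcohol
Product: 26 C5 aldehyde
Conditions: Dess–Martin periodinane, NaHCO3, CH2Cl2, rt
Reagents that add atoms: none
Why: Dess–Martin oxidation of a neopentyl alcohol gives an aldehyde that has no α‑hydrogen and so can neither epimerise nor eliminate benzyloxide.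

**Step 17**
Reactants: 26 C5 aldehyde
Product: 27 (E)‑enone (C6–C5H=C4H–C3(=O)–C2H2–C1H3)
Conditions: (MeO)2P(O)CH2C(O)Et, NaH, THF, 0 → 50 °C
Reagents that add atoms: dimethyl (2‑oxobutyl)phosphonate, CCC(=O)CP(=O)(OC)OC
Why: Horner–Wadsworth–Emmons olefination with a stabilised keto phosphonate brings C4 to C1 and gives the E‑enone; the substrate has no enolisable position, so the hindered aldehyde can be forced with the preformed sodium phosphonate.

**Step 18**
Reactants: 27 (E)‑enone
Product: 28 hydroxy ketone (C7 as CH2OH, saturated C5–C4, ketone at C3; in equilibrium with its hemiketal)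
Conditions: H2 (1 atm), 10% Pd/C, EtOAc, rt
Reagents that add atoms: none
Why: Heterogeneous catalytic hydrogenation saturates the conjugated disubstituted alkene and hydrogenolyses the benzyl ether, while the tetrasubstituted C12=C13 alkene is too hindered to be reduced.

**Step 19**
Reactants: 28 hydroxy ketone
Product: 30 spiro dihydropyran malonate, via hemiketal 29 (not isolated)
Conditions: PPTS (10 mol %), toluene, 4 Å MS, 90 °C
Reagents that add atoms: none
Why: Acid‑catalysed hemiketalisation of O8 onto the C3 ketone and dehydration give the six‑membered endocyclic enol ether, the more stable isomer under equilibrating conditions, and the silyl ethers tolerate this weak acid in a non‑nucleophilic solvent.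

**Step 20**
Reactants: 30 spiro dihydropyran malonate
Product: 33 spiro dihydropyran monoester (C17–H syn to H14, CO2Me on the C6 side), via lithium carboxylate 31 (not isolated), via lithium ester enolate 32 (not isolated)
Conditions: LiCl, H2O (2 equiv), DMSO, 140 °C
Reagents that add atoms: none
Why: Krapcho dealkoxycarbonylation (chloride SN2 demethylation, decarboxylation, protonation of the ester enolate by water) sets C17 by proton delivery to the ring B face opposite the bulky spiro substituent at C6; it is placed here because the molecule then holds neither a Michael acceptor nor a free hydroxyl or acid that could trap the enolate or deliver the proton from the wrong face.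

**Step 21**
Reactants: 33 spiro dihydropyran monoester
Product: 34 diol (C20 and C22 as CH2OH)
Conditions: Bu4NF, THF, rt → 40 °C
Reagents that add atoms: none
Why: Fluoride‑induced desilylation removes both silyl ethers in a basic medium that cannot hydrolyse the enol ether.

**Step 22**
Reactants: 34 diol
Product: 35 1,5‑dialdehyde (C20 and C22 as CHO)
Conditions: (COCl)2, DMSO, CH2Cl2, −78 °C; Et3N, → −20 °C
Reagents that add atoms: none
Why: Swern oxidation takes both primary alcohols to aldehydes in a medium that is never acidic, so the enol ether survives; should C9 epimerise next to the C22 aldehyde, only the configuration syn to C20 can go on to bridge.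

**Step 23**
Reactants: 35 1,5‑dialdehyde
Product: 38 target CNP0159589.2, via amino aldehyde 36 (not isolated), via cyclic iminium ion 37 (not isolated)
Conditions: MeNH2 (2 M in THF), 4 Å MS, ClCH2CH2Cl, 0 °C; NaBH(OAc)3, 0 °C → rt
Reagents that add atoms: methylamine, CN
Why: Double reductive amination: the amine condenses first with the less hindered C22 aldehyde and is reduced, then the secondary amine closes onto the neopentyl C20 aldehyde as a six‑membered iminium ion that is reduced in turn, forming the piperidine without a new stereocentre and without added acid.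

## Compound list

1 | cyclopent‑2‑en‑1‑one | O=C1C=CCC1 | starting material
2 | dimethyl malonate | COC(=O)CC(=O)OC | starting material
3 | dimethyl (S)‑2‑(3‑oxocyclopentyl)malonate | O=C1C[C@H](CC1)C(C(=O)OC)C(=O)OC | intermediate
4 | 3‑chloropropane‑1,2‑diol (racemic) | OCC(O)CCl | starting material
5 | 1‑chloro‑3‑(tert‑butyldiphenylsilyloxy)propan‑2‑ol | ClCC(O)CO[Si](c1ccccc1)(c1ccccc1)C(C)(C)C | intermediate
6 | 1‑chloro‑3‑(tert‑butyldiphenylsilyloxy)propan‑2‑one | ClCC(=O)CO[Si](c1ccccc1)(c1ccccc1)C(C)(C)C | intermediate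
7 | dimethyl 2‑[(S)‑3‑oxocyclopentyl]‑2‑[2‑oxo‑3‑(tert‑butyldiphenylsilyloxy)propyl]malonate | O=C1C[C@H](CC1)C(CC(=O)CO[Si](c2ccccc2)(c2ccccc2)C(C)(C)C)(C(=O)OC)C(=O)OC | intermediate
8 | aldol adduct: cis‑fused bicyclic β‑hydroxy ketone with OH at C19 (formed in situ; C13 and C19 not defined) | O=C1CC[C@H]2C1C(O)(CO[Si](c3ccccc3)(c3ccccc3)C(C)(C)C)CC2(C(=O)OC)C(=O)OC | intermediate
9 | bicyclic enone: dimethyl (6aS)‑3‑[(tert‑butyldiphenylsilyloxy)methyl]‑4‑oxo‑4,5,6,6a‑tetrahydropentalene‑1,1(2H)‑dicarboxylate | O=C1CC[C@H]2C1=C(CO[Si](c3ccccc3)(c3ccccc3)C(C)(C)C)CC2(C(=O)OC)C(=O)OC | intermediate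
10 | allyl carbinol: dimethyl (4S,6aS)‑4‑allyl‑3‑[(tert‑butyldiphenylsilyloxy)methyl]‑4‑hydroxy‑4,5,6,6a‑tetrahydropentalene‑1,1(2H)‑dicarboxylate | O[C@]1(CC=C)CC[C@H]2C1=C(CO[Si](c3ccccc3)(c3ccccc3)C(C)(C)C)CC2(C(=O)OC)C(=O)OC | intermediate
11 | propenyl carbinol: dimethyl (4S,6aS)‑3‑[(tert‑butyldiphenylsilyloxy)methyl]‑4‑hydroxy‑4‑[(E)‑prop‑1‑enyl]‑4,5,6,6a‑tetrahydropentalene‑1,1(2H)‑dicarboxylate | O[C@]1(/C=C/C)CC[C@H]2C1=C(CO[Si](c3ccccc3)(c3ccccc3)C(C)(C)C)CC2(C(=O)OC)C(=O)OC | intermediate
12 | furan‑2(5H)‑one | O=C1C=CCO1 | starting material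
13 | (R)‑4‑vinyldihydrofuran‑2(3H)‑one | O=C1C[C@H](C=C)CO1 | intermediate
14 | (3R,4S)‑3‑[(benzyloxy)methyl]‑4‑vinyldihydrofuran‑2(3H)‑one | O=C1[C@@H](COCc2ccccc2)[C@H](C=C)CO1 | intermediate
15 | potassium (2R,3S)‑2‑[(benzyloxy)methyl]‑3‑(hydroxymethyl)pent‑4‑enoate (formed in situ) | [K+].[O-]C(=O)[C@@H](COCc1ccccc1)[C@@H](CO)C=C | intermediate
16 | tert‑butyldiphenylsilyl (2R,3S)‑2‑[(benzyloxy)methyl]‑3‑[(tert‑butyldiphenylsilyloxy)methyl]pent‑4‑enoate (formed in situ) | O=C(O[Si](c1ccccc1)(c1ccccc1)C(C)(C)C)[C@@H](COCc1ccccc1)[C@@H](CO[Si](c1ccccc1)(c1ccccc1)C(C)(C)C)C=C | intermediate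
17 | (2R,3S)‑2‑[(benzyloxy)methyl]‑3‑[(tert‑butyldiphenylsilyloxy)methyl]pent‑4‑enoic acid | OC(=O)[C@@H](COCc1ccccc1)[C@@H](CO[Si](c1ccccc1)(c1ccccc1)C(C)(C)C)C=C | intermediate
18 | acid chloride of 17 (formed in situ) | ClC(=O)[C@@H](COCc1ccccc1)[C@@H](CO[Si](c1ccccc1)(c1ccccc1)C(C)(C)C)C=C | intermediate
19 | tertiary allylic ester diene (C12 ester of 11 with 17) | C=C[C@H](CO[Si](c1ccccc1)(c1ccccc1)C(C)(C)C)[C@H](COCc1ccccc1)C(=O)O[C@]2(/C=C/C)CC[C@H]3C2=C(CO[Si](c4ccccc4)(c4ccccc4)C(C)(C)C)CC3(C(=O)OC)C(=O)OC | intermediate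
20 | unsaturated spiro lactone (cis C10=C11 in the seven‑membered lactone) | O=C1[C@@H](COCc2ccccc2)[C@@H](CO[Si](c2ccccc2)(c2ccccc2)C(C)(C)C)C=C[C@@]3(O1)CC[C@H]4C3=C(CO[Si](c5ccccc5)(c5ccccc5)C(C)(C)C)CC4(C(=O)OC)C(=O)OC | intermediate
21 | saturated spiro lactone (ring oxygen on C12 anti to H14) | O=C1[C@@H](COCc2ccccc2)[C@@H](CO[Si](c2ccccc2)(c2ccccc2)C(C)(C)C)CC[C@@]3(O1)CC[C@H]4C3=C(CO[Si](c5ccccc5)(c5ccccc5)C(C)(C)C)CC4(C(=O)OC)C(=O)OC | intermediate
22 | trimethylsilyl ketene acetal of 21 (C6=C5; formed in situ) | C[Si](C)(C)OC1=C(COCc2ccccc2)[C@@H](CO[Si](c2ccccc2)(c2ccccc2)C(C)(C)C)CC[C@@]3(O1)CC[C@H]4C3=C(CO[Si](c5ccccc5)(c5ccccc5)C(C)(C)C)CC4(C(=O)OC)C(=O)OC | intermediate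
23 | trimethylsilyl ester of 24 (formed in situ) | C[Si](C)(C)OC(=O)[C@]2(COCc5ccccc5)[C@@H](CO[Si](c5ccccc5)(c5ccccc5)C(C)(C)C)CCC3=C4[C@H](CC3)C(C(=O)OC)(C(=O)OC)C[C@@]42CO[Si](c5ccccc5)(c5ccccc5)C(C)(C)C | intermediate
24 | cycloheptene carboxylic acid (C6: CO2H, CH2OBn; C19: CH2OTBDPS anti to C6 across ring B, syn to H14) | OC(=O)[C@]2(COCc5ccccc5)[C@@H](CO[Si](c5ccccc5)(c5ccccc5)C(C)(C)C)CCC3=C4[C@H](CC3)C(C(=O)OC)(C(=O)OC)C[C@@]42CO[Si](c5ccccc5)(c5ccccc5)C(C)(C)C | intermediate
25 | primary alcohol (C5 as CH2OH) | OC[C@]2(COCc5ccccc5)[C@@H](CO[Si](c5ccccc5)(c5ccccc5)C(C)(C)C)CCC3=C4[C@H](CC3)C(C(=O)OC)(C(=O)OC)C[C@@]42CO[Si](c5ccccc5)(c5ccccc5)C(C)(C)C | intermediate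
26 | C5 aldehyde | O=C[C@]2(COCc5ccccc5)[C@@H](CO[Si](c5ccccc5)(c5ccccc5)C(C)(C)C)CCC3=C4[C@H](CC3)C(C(=O)OC)(C(=O)OC)C[C@@]42CO[Si](c5ccccc5)(c5ccccc5)C(C)(C)C | intermediate
27 | (E)‑enone | CCC(=O)/C=C/[C@]2(COCc5ccccc5)[C@@H](CO[Si](c5ccccc5)(c5ccccc5)C(C)(C)C)CCC3=C4[C@H](CC3)C(C(=O)OC)(C(=O)OC)C[C@@]42CO[Si](c5ccccc5)(c5ccccc5)C(C)(C)C | intermediate
28 | hydroxy ketone | CCC(=O)CC[C@]2(CO)[C@@H](CO[Si](c5ccccc5)(c5ccccc5)C(C)(C)C)CCC3=C4[C@H](CC3)C(C(=O)OC)(C(=O)OC)C[C@@]42CO[Si](c5ccccc5)(c5ccccc5)C(C)(C)C | intermediate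
29 | six‑membered hemiketal of 28 (formed in situ; C3 not defined) | CCC1(O)CC[C@]2(CO1)[C@@H](CO[Si](c5ccccc5)(c5ccccc5)C(C)(C)C)CCC3=C4[C@H](CC3)C(C(=O)OC)(C(=O)OC)C[C@@]42CO[Si](c5ccccc5)(c5ccccc5)C(C)(C)C | intermediate
30 | spiro dihydropyran malonate | CCC1=CC[C@]2(CO1)[C@@H](CO[Si](c5ccccc5)(c5ccccc5)C(C)(C)C)CCC3=C4[C@H](CC3)C(C(=O)OC)(C(=O)OC)C[C@@]42CO[Si](c5ccccc5)(c5ccccc5)C(C)(C)C | intermediate
31 | lithium carboxylate half ester (formed in situ; C17 not defined) | [Li+].CCC1=CC[C@]2(CO1)[C@@H](CO[Si](c5ccccc5)(c5ccccc5)C(C)(C)C)CCC3=C4[C@H](CC3)C(C(=O)OC)(C(=O)[O-])C[C@@]42CO[Si](c5ccccc5)(c5ccccc5)C(C)(C)C | intermediate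
32 | lithium ester enolate at C17 (formed in situ) | [Li+].CCC1=CC[C@]2(CO1)[C@@H](CO[Si](c5ccccc5)(c5ccccc5)C(C)(C)C)CCC3=C4[C@H](CC3)C(=C([O-])OC)C[C@@]42CO[Si](c5ccccc5)(c5ccccc5)C(C)(C)C | intermediate
33 | spiro dihydropyran monoester bis‑silyl ether | CCC1=CC[C@]2(CO1)[C@@H](CO[Si](c5ccccc5)(c5ccccc5)C(C)(C)C)CCC3=C4[C@H](CC3)[C@H](C(=O)OC)C[C@@]42CO[Si](c5ccccc5)(c5ccccc5)C(C)(C)C | intermediate
34 | diol | CCC1=CC[C@]2(CO1)[C@@H](CO)CCC3=C4[C@H](CC3)[C@H](C(=O)OC)C[C@@]42CO | intermediate
35 | 1,5‑dialdehyde | CCC1=CC[C@]2(CO1)[C@@H](C=O)CCC3=C4[C@H](CC3)[C@H](C(=O)OC)C[C@@]42C=O | intermediate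
36 | amino aldehyde (C22–NHMe, C20 CHO; formed in situ) | CCC1=CC[C@]2(CO1)[C@@H](CNC)CCC3=C4[C@H](CC3)[C@H](C(=O)OC)C[C@@]42C=O | intermediate
37 | cyclic iminium ion (C20=N21, acetate salt; formed in situ) | CC(=O)[O-].CCC1=CC[C@]2(CO1)[C@@H]1CCC3=C4[C@H](CC3)[C@H](C(=O)OC)C[C@@]42C=[N+](C)C1 | intermediate
38 | CNP0159589.2 | CCC1=CC[C@]2(CO1)[C@@H]1CCC3=C4[C@H](CC3)[C@H](C(=O)OC)C[C@@]42CN(C)C1 | target

## Step count and risks

Total: 23 steps. Longest linear sequence: 19 steps, from 4 through steps 2–7 and 11–23.

**Step 14 (Ireland–Claisen).** The crowded boat may not be reached before the tertiary allylic C12–O bond ionises (fragmentation, or a [1,3] shift to a spiro cyclopentane), or benzyloxide may be lost during enolisation.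

**Step 6 (allylation).** The facial selectivity may be poor or the turnover low, because the ketone is hindered and the catalyst must override a substrate without bias. The fallback gives up induction and relies on separation. It sets out from enone 9 and comes back at carbinol 10. Allylmagnesium bromide with anhydrous CeCl3 in THF at −78 °C adds 1,2 and gives 10 together with its C12‑epimeric allyl carbinol F1. The two are diastereomers and are separated by chromatography; only 10 is carried into step 7.

**Step 20 (Krapcho).** Protonation of the enolate may occur from the wrong face, or the ester may equilibrate at 140 °C toward the epimer with the ester away from C6. The fallback replaces the hot decarboxylative protonation by a cold protonation of a preformed enolate. It sets out from malonate 30 and comes back at monoester 33. The Krapcho mixture of 33 and the C17‑epimeric monoester F2 is deprotonated with LiN(iPr)2 in THF at −78 °C to the lithium enolate 32 and quenched at that temperature with 2,6‑di‑tert‑butylphenol, a bulky proton donor that can approach C17 only on the face syn to H14.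

## Further compounds

F1 | step 6 | C12‑epimeric allyl carbinol | O[C@@]1(CC=C)CC[C@H]2C1=C(CO[Si](c3ccccc3)(c3ccccc3)C(C)(C)C)CC2(C(=O)OC)C(=O)OC
F2 | step 20 | C17‑epimeric monoester | CCC1=CC[C@]2(CO1)[C@@H](CO[Si](c5ccccc5)(c5ccccc5)C(C)(C)C)CCC3=C4[C@H](CC3)[C@@H](C(=O)OC)C[C@@]42CO[Si](c5ccccc5)(c5ccccc5)C(C)(C)C
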